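**Assumption:** the given SMILES is read as the (3R) enantiomer, with chroman numbering O1, C2 (gem-dimethyl), C3 (carbinol), C5/C7 (OH), C6 (prenyl), C8 (benzoyl).

## Retrosynthetic overview

- The target is opened at the C6–prenyl bond: C6 is the only unsubstituted ring carbon of (3R)-8-benzoyl-2,2-dimethylchromane-3,5,7-triol, so a late phenoxide C-prenylation has no regiochemical choice.
- The C3 carbinol comes from catalyst-controlled reduction of the corresponding 2,2-dimethylchroman-3-one.
- Key disconnection C4–C4a: the chroman-3-one comes from an aryl 1,1-dimethylpropargyl ether. Gold-catalysed alkyne oxidation gives an α-oxo gold carbene, in which the ketone α-carbon is an electrophile (an enolonium equivalent), and the nucleophilic arene carbon captures it.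
- The propargyl ether comes from 2,4,6-trihydroxybenzophenone, masked at the para OH so that the ether is placed on an ortho OH; this fixes the benzoyl group at C8.
- Ring order: both benzene rings are bought; the dihydropyranone ring is the only ring formed, in the key step.

## Route

Step 1
Reactants: 1 phlorobenzophenone (2,4,6-trihydroxybenzophenone)
Product: 2 [2,6-dihydroxy-4-(methoxymethoxy)phenyl](phenyl)methanone
Conditions: MOMCl (1.05 equiv), iPr2NEt (1.2 equiv), THF, 0 °C
Reagents that add atoms: chloromethyl methyl ether (MOMCl), COCCl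
Why: Williamson-type O-alkylation (MOM protection) is selective for the 4-OH because it is the only hydroxyl not hydrogen-bonded to the benzoyl carbonyl and, being para to it, the most acidic, so one equivalent blocks exactly the oxygen that must not take part in ring formation.

Step 2
Reactants: 2 [2,6-dihydroxy-4-(methoxymethoxy)phenyl](phenyl)methanone; 3 tertiary propargylic chloride 3-chloro-3-methylbut-1-yne
Product: 4 [2-hydroxy-4-(methoxymethoxy)-6-(2-methylbut-3-yn-2-yloxy)phenyl](phenyl)methanone
Conditions: 3 (1.5 equiv), DBU (1.6 equiv), CuCl2·2H2O (1 mol%), MeCN, 0 °C to rt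
Reagents that add atoms: none
Why: Copper-catalysed propargylic etherification (via a copper acetylide/allenylidene-type electrophile that tolerates the tertiary centre) alkylates one of the two equivalent ortho hydroxyls, after which the remaining one is locked in the chelate to the carbonyl and resists a second alkylation.

Step 3
Reactants: 4 [2-hydroxy-4-(methoxymethoxy)-6-(2-methylbut-3-yn-2-yloxy)phenyl](phenyl)methanone
Product: 6 [7-hydroxy-5-(methoxymethoxy)-2,2-dimethyl-3-oxochroman-8-yl](phenyl)methanone, via alpha-oxo gold carbene 5 (not isolated)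
Conditions: Me4tBuXPhosAuNTf2 (5 mol%), 3,5-dichloropyridine N-oxide (1.3 equiv, slow addition), DCE, rt
Reagents that add atoms: 3,5-dichloropyridine N-oxide, [O-][n+]1cc(Cl)cc(Cl)c1
Why: Gold-catalysed alkyne oxidation, in which the N-oxide adds to the internal carbon of the gold-activated terminal alkyne and N–O cleavage gives carbene 5 whose carbon (the α-carbon of the new ketone, an enolonium equivalent) is captured by the electron-rich arene carbon ortho to the ether oxygen (the other ortho position carries the benzoyl group) in a six-membered Friedel–Crafts-type closure followed by protodeauration, so that an arene carbon and a ketone α-carbon, both nucleophiles in ordinary chemistry, are joined.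

Step 4
Reactants: 6 [7-hydroxy-5-(methoxymethoxy)-2,2-dimethyl-3-oxochroman-8-yl](phenyl)methanone
Product: 8 (3R)-8-benzoyl-2,2-dimethylchromane-3,5,7-triol, via MOM-protected (3R)-chromanol 7 (not isolated)
Conditions: (S)-Me-CBS (20 mol%), catecholborane (2 equiv), toluene, –78 to –40 °C; then MeOH, 3 M HCl in MeOH, 45 °C
Reagents that add atoms: none
Why: Corey–Bakshi–Shibata reduction, in which the ketone binds the oxazaborolidine boron anti to its larger flank (the quaternary C2 carrying the aryloxy group) so that hydride is delivered to the face giving the (3R) alcohol (the same sense as pinacolone giving the (R) carbinol with the (S) catalyst), the hindered chelated diaryl ketone is left alone at low temperature, and the acidic methanol work-up then cleaves the MOM acetal without touching the tertiary aryl ether.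

Step 5
Reactants: 8 (3R)-8-benzoyl-2,2-dimethylchromane-3,5,7-triol; 9 prenyl bromide (1-bromo-3-methylbut-2-ene)
Product: 10 (3R)-8-benzoyl-2,2-dimethyl-6-(3-methylbut-2-en-1-yl)chromane-3,5,7-triol
Conditions: 9 (1.1 equiv), 5% aq. KOH (2.2 equiv), 0 °C to rt
Reagents that add atoms: none
Why: Base-mediated C-alkylation of an acylphloroglucinol-type phenoxide, in which water shields the phenoxide oxygens by hydrogen bonding so the ambident anion reacts with the allylic bromide at C6, the only unsubstituted ring carbon and flanked by both phenoxide oxygens, while the C3 stereocentre is not involved.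

## Compound list

1 | phlorobenzophenone (2,4,6-trihydroxybenzophenone) | O=C(c1ccccc1)c1c(O)cc(O)cc1O | starting material
2 | [2,6-dihydroxy-4-(methoxymethoxy)phenyl](phenyl)methanone | COCOc1cc(O)c(C(=O)c2ccccc2)c(O)c1 | intermediate
3 | 3-chloro-3-methylbut-1-yne | CC(C)(Cl)C#C | starting material
4 | [2-hydroxy-4-(methoxymethoxy)-6-(2-methylbut-3-yn-2-yloxy)phenyl](phenyl)methanone | COCOc1cc(O)c(C(=O)c2ccccc2)c(OC(C)(C)C#C)c1 | intermediate
5 | alpha-oxo gold carbene [(Me4tBuXPhos)Au=CH–C(=O)–CMe2–OAr]NTf2 | COCOc1cc(O)c(C(=O)c2ccccc2)c(OC(C)(C)C(=O)C=[Au][P+](C(C)(C)C)(C(C)(C)C)c2c(C)c(C)c(C)c(C)c2-c2c(C(C)C)cc(C(C)C)cc2C(C)C)c1.[N-](S(=O)(=O)C(F)(F)F)S(=O)(=O)C(F)(F)F | intermediate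
6 | [7-hydroxy-5-(methoxymethoxy)-2,2-dimethyl-3-oxochroman-8-yl](phenyl)methanone | COCOc1cc(O)c(C(=O)c2ccccc2)c2OC(C)(C)C(=O)Cc12 | intermediate
7 | [(3R)-3,7-dihydroxy-5-(methoxymethoxy)-2,2-dimethylchroman-8-yl](phenyl)methanone | COCOc1cc(O)c(C(=O)c2ccccc2)c2OC(C)(C)[C@H](O)Cc12 | intermediate
8 | (3R)-8-benzoyl-2,2-dimethylchromane-3,5,7-triol | Oc1cc(O)c(C(=O)c2ccccc2)c2OC(C)(C)[C@H](O)Cc12 | intermediate
9 | prenyl bromide (1-bromo-3-methylbut-2-ene) | CC(C)=CCBr | starting material
10 | (3R)-8-benzoyl-2,2-dimethyl-6-(3-methylbut-2-en-1-yl)chromane-3,5,7-triol | CC(C)=CCc1c(O)c2c(c(C(=O)c3ccccc3)c1O)OC(C)(C)[C@H](O)C2 | target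

## Step count and risks

Total steps: 5. Longest linear sequence: 5 (1 → 2 → 4 → 6 → 8 → 10).

**Step 3 (key ring closure).** The likely failures are direct gold-catalysed hydroarylation of the 1,1-dimethylpropargyl ether to the 2H-chromene, and a second oxidation of the carbene to the keto-aldehyde. The fallback makes the same C4–C4a bond with a different α-carbonyl electrophile; it sets out from 2 and comes back at 6.
- O-Alkylation of 2 with 3-bromo-3-methylbutan-2-one (K2CO3, DMF, 50 °C) gives 3-[2-benzoyl-3-hydroxy-5-(methoxymethoxy)phenoxy]-3-methylbutan-2-one F1.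
- LiHMDS (2.2 equiv) and TMSCl (THF, –78 °C) silylate the phenol and the only enolisable side, the methyl group, to give the bis-silylated silyl enol ether F2.
- NBS (THF, –78 °C) and aqueous work-up give 1-bromo-3-[2-benzoyl-3-hydroxy-5-(methoxymethoxy)phenoxy]-3-methylbutan-2-one F3.
- K2CO3 and NaI (acetone, 50 °C) close the ring by intramolecular C-alkylation of the phenoxide at the carbon para to the phenoxide oxygen and ortho to the ether, giving 6.

**Step 4 (enantioselective reduction).** The ketone is flanked by a quaternary and a benzylic carbon, and the enantiomeric excess on this substrate is not known. The fallback replaces catalyst control by resolution with recycling; it sets out from 6 and comes back at 7.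
- NaBH4 (MeOH, –20 °C) reduces only the dialkyl ketone to racemic [3,7-dihydroxy-5-(methoxymethoxy)-2,2-dimethylchroman-8-yl](phenyl)methanone F4.
- Preparative chiral SFC on an amylose-based phase delivers 7, which is deprotected with HCl in MeOH as in step 4.
- The unwanted (3S)-[3,7-dihydroxy-5-(methoxymethoxy)-2,2-dimethylchroman-8-yl](phenyl)methanone F5 is oxidised back to 6 with Dess–Martin periodinane and recycled.

**Step 5 (C-prenylation).** O-Prenylation and a second, dearomatising alkylation at C6 compete, and yields for this reaction type are usually modest. The fallback replaces phenoxide alkylation by halogenation and cross-coupling; it sets out from 8 and comes back at 10.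
- NIS (1.0 equiv, DMF, 0 °C) iodinates the only free ring position to give (3R)-8-benzoyl-6-iodo-2,2-dimethylchromane-3,5,7-triol F6.
- Stille coupling with tributyl(3-methylbut-2-en-1-yl)stannane (Pd(PPh3)4 5 mol%, DMF, 80 °C) gives 10.

## Further compounds

F1 | step 3 | 3-[2-benzoyl-3-hydroxy-5-(methoxymethoxy)phenoxy]-3-methylbutan-2-one | COCOc1cc(O)c(C(=O)c2ccccc2)c(OC(C)(C)C(C)=O)c1
F2 | step 3 | [4-(methoxymethoxy)-2-(trimethylsilyloxy)-6-{[2-methyl-3-(trimethylsilyloxy)but-3-en-2-yl]oxy}phenyl](phenyl)methanone | COCOc1cc(O[Si](C)(C)C)c(C(=O)c2ccccc2)c(OC(C)(C)C(=C)O[Si](C)(C)C)c1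
F3 | step 3 | 1-bromo-3-[2-benzoyl-3-hydroxy-5-(methoxymethoxy)phenoxy]-3-methylbutan-2-one | COCOc1cc(O)c(C(=O)c2ccccc2)c(OC(C)(C)C(=O)CBr)c1
F4 | step 4 | racemic [3,7-dihydroxy-5-(methoxymethoxy)-2,2-dimethylchroman-8-yl](phenyl)methanone | COCOc1cc(O)c(C(=O)c2ccccc2)c2OC(C)(C)C(O)Cc12
F5 | step 4 | [(3S)-3,7-dihydroxy-5-(methoxymethoxy)-2,2-dimethylchroman-8-yl](phenyl)methanone | COCOc1cc(O)c(C(=O)c2ccccc2)c2OC(C)(C)[C@@H](O)Cc12
F6 | step 5 | (3R)-8-benzoyl-6-iodo-2,2-dimethylchromane-3,5,7-triol | Oc1c(I)c(O)c(C(=O)c2ccccc2)c2OC(C)(C)[C@H](O)Cc12
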